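3 questions stood on this flask, which held half the autumn charge of substrate under the same gas phase.

| flask | substrate | gas phase | remark | time |
|---|---|---|---|---|
| autumn | 0.040 M | 4.5 mM (held) | run made earlier |  |
| flask | 0.020 M | 4.5 mM (held) |  | 8.0 min |

autumn run (percent of the substrate charged)

| time / s | target / % | substrate / % |
|---|---|---|
| 10.0 | 0.7 | 95.0 |
| 20.0 | 0.8 | 91.6 |
| 30.0 | 2.2 | 86.8 |
| 50.0 | 2.6 | 78.7 |
| 80.0 | 5.7 | 67.3 |
| 90.0 | 4.9 | 63.4 |

(scatter of a reading: 0.5 percentage points)

- at the start none of the gas phase is in solution

- target at 8.0 min, in percent of the substrate charged
- the change that raises the amount of target at 8.0 min, in percent of the substrate charged most ("none" if none brings more than 2 percentage points) (north / south / none)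
- amount of target at 8.0 min, in percent of the substrate charged, after south

- north: doubling the transfer coefficient of the gas phase, all else as stated
- south: doubling the saturation concentration of gas phase, all else as stated

1. The autumn substrate fell first order at 0.304 min⁻¹, which said that the percentage lost ignores the charge; yet I took target to need gas, and the solution saturates at 4.5 mM, which is 11.3% of the autumn charge but 22.5% of this flask's, so the two did not seem to go together.

2. I cleared this up through my feed ratio, target formed over substrate lost any other way 0.181, which I read from the last two autumn readings as a ratio of amounts accumulated since the start, not of rates at one moment.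

3. I assumed that gas arrives at a molar rate that ignores the charge while the other loss follows [substrate], so the ratio in this flask became twice the autumn one, 0.361, and I expected it to climb as [substrate] fell.

4. With 91.2% of the substrate lost, I reckoned about 24.2% target.

5. The forecast differed from my figure, giving 13.4%, then south as the best change with 24% after south, and it held: “Faster gas transfer should barely help, because there is no lag to remove.”

6. The steps behind the flask were these:

    gas phase ⇌ dissolved gas, rate k1*(csat - [dissolved gas]) (kL = 0.570 min⁻¹)
    substrate + dissolved gas → target (k = 82.0 M⁻¹ min⁻¹)
    substrate → side product (k = 0.250 min⁻¹)
    target ⇌ isomer of the product (K = 0.250, k = 0.110 min⁻¹)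
    dissolved gas + target → over-reaction product (k = 25.0 M⁻¹ min⁻¹)

7. The flask gave 19.5%, and north won with 2.7 percentage points against 0.51 points for south, which reached 20.0%. Counting isomer of the product and over-reaction product with target, the flask's feed ratio at 8.00 min stood at 0.478, higher than my 0.361. For a neighbour flask charged with 0.080 M, the same scaling gave 0.0903, while the same count gave a higher 0.215, and its target stood at 12.2%.

Readings and results come from a simulation for substances that don't exist, and the scatter is random.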